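**Retrosynthetic overview**

- The last bond made is Ca–C8 of the second coumarin: Heck coupling of the vinyl group on the quaternary ring carbon with 8-iodo-7-methoxycoumarin.
- The strategy rests on the cyclohexene ring C1–C6: C1 is quaternary and carries methyl and the alkene Cb=Ca, C6 is the CH-aryl carbon, and C4(Me)=C5 is the ring alkene. Both alkenes hang on the C1–C6 bond, so exchanging their partners (Cb with C5, Ca with a methylene on C4) gives a cyclobutene made of C1, Cb, C5 and C6 with a 3-methylbut-3-enyl chain on C1. In the forward sense this is a ring-rearrangement metathesis.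
- The cyclobutene comes from a cyclobutanone (enol triflate, then reduction), with the isopropenyl group unmasked late from a silyl ether through the methyl ketone. The cyclobutanone comes from an auxiliary-controlled keteniminium [2+2] on an E-trisubstituted styrene, which sets C1 and C6 with methyl cis to aryl.
- The E-styrene comes from silyl-protected hex-5-yn-2-ol by methylalumination and Negishi coupling with the same aryl iodide, itself made from umbelliferone.
- Ring order: the coumarin rings are bought; the four-membered ring forms in step 7; the six-membered ring forms in step 13 at the expense of the four-membered ring.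

Key step: step 13

**Remarks on the chemistry (assumptions)**

- The sense of induction in step 7 follows a steric model in which the alkene turns its aryl group away from the pyrrolidine methyl that shields the attacked face. On this model the (2R,5R)-amine gives the (2R,3R)-cyclobutanone; if the other face is found to be favoured, the (2S,5S)-amine is used in step 6.
- The iminium carbon of the keteniminium ion is taken to bond to the aryl-bearing alkene carbon. The opposite orientation would place the carbonyl next to the quaternary carbon, and steps 8 and 9 would carry that isomer to the same cyclobutene.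
- All compounds between step 3 and step 10 are mixtures of both epimers at the side-chain carbinol carbon; this centre is removed in step 11.

**Route**

Step 1
Reactants: 1 umbelliferone (7-hydroxy-2H-chromen-2-one)
Product: 2 7-hydroxy-8-iodo-2H-chromen-2-one
Conditions: I2, KI, aq. NH3, rt
Reagents that add atoms: iodine, [I][I]
Why: Electrophilic aromatic iodination of the phenoxide should go to C8, the carbon ortho to the phenoxide oxygen and flanked by both ring oxygens, where 7-hydroxycoumarins normally take electrophiles.

Step 2
Reactants: 2 7-hydroxy-8-iodo-2H-chromen-2-one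
Product: 3 8-iodo-7-methoxy-2H-chromen-2-one
Conditions: MeI, K2CO3, acetone, reflux
Reagents that add atoms: iodomethane, CI
Why: Williamson O-methylation of the phenoxide, under which the lactone is not touched by carbonate in acetone.

Step 3
Reactants: 4 hex-5-yn-2-one
Product: 5 hex-5-yn-2-ol (racemic)
Conditions: NaBH4, MeOH, 0 °C
Reagents that add atoms: none
Why: Borohydride reduction of the methyl ketone leaves the terminal alkyne alone, and the carbinol centre may stay racemic because it is oxidised away again in step 11.

Step 4
Reactants: 5 hex-5-yn-2-ol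
Product: 6 tert-butyl(hex-5-yn-2-yloxy)diphenylsilane
Conditions: t-BuPh2SiCl, imidazole, DMF, rt
Reagents that add atoms: tert-butyl(chloro)diphenylsilane, CC(C)(C)[Si](Cl)(c1ccccc1)c1ccccc1
Why: Silylation of the secondary alcohol; the later methyl ketone is carried as a robust silyl ether because a ketal would be at risk from Me3Al in step 5 and from the triflic-anhydride-activated amide in step 7, while a free ketone or the isopropenyl group itself would compete for the keteniminium ion.

Step 5
Reactants: 6 tert-butyl(hex-5-yn-2-yloxy)diphenylsilane; 3 8-iodo-7-methoxy-2H-chromen-2-one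
Product: 8 8-[(1E)-5-(tert-butyldiphenylsilyloxy)-2-methylhex-1-en-1-yl]-7-methoxy-2H-chromen-2-one, via alkenylalane 7 (not isolated)
Conditions: Me3Al, Cp2ZrCl2 (cat.), CH2Cl2, 0 °C to rt; volatiles removed in vacuo; then 3, ZnCl2 (cat.), Pd2(dba)3 (cat.), SPhos, THF, 50 °C
Reagents that add atoms: trimethylaluminium, C[Al](C)C
Why: Zirconium-catalysed methylalumination of the terminal alkyne (Negishi carboalumination) adds methyl and aluminium syn with aluminium on the terminal carbon, and the palladium-catalysed Negishi coupling of the alkenylalane with the aryl iodide goes with retention, so the aryl group ends cis to the new methyl group and trans to the chain (E).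

Step 6
Reactants: 9 (2R,5R)-2,5-dimethylpyrrolidine
Product: 10 1-[(2R,5R)-2,5-dimethylpyrrolidin-1-yl]ethan-1-one
Conditions: Ac2O, Et3N, CH2Cl2, 0 °C to rt
Reagents that add atoms: acetic anhydride, CC(=O)OC(C)=O
Why: N-Acetylation of the secondary amine gives the acetamide that serves as a chiral ketene equivalent, a C2-symmetric amine being chosen because the unsubstituted keteniminium ion offers no other handle for face discrimination.

Step 7
Reactants: 8 8-[(1E)-5-(tert-butyldiphenylsilyloxy)-2-methylhex-1-en-1-yl]-7-methoxy-2H-chromen-2-one; 10 1-[(2R,5R)-2,5-dimethylpyrrolidin-1-yl]ethan-1-one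
Product: 13 (2R,3R)-3-[3-(tert-butyldiphenylsilyloxy)butyl]-2-(7-methoxy-2-oxo-2H-chromen-8-yl)-3-methylcyclobutan-1-one, via keteniminium triflate 11 (not isolated), via cyclobutaniminium triflate 12 (not isolated)
Conditions: Tf2O, 2,4,6-collidine, ClCH2CH2Cl, −20 °C to reflux; then H2O, 60 °C
Reagents that add atoms: water, O
Why: Ghosez keteniminium–alkene [2+2] cycloaddition followed by hydrolysis of the cyclobutaniminium salt: both new C–C bonds form on one face of the alkene, which carries the E geometry of 8 over into methyl cis to aryl, and the C2-symmetric pyrrolidine, one methyl group of which shields each face of the iminium carbon, is expected to admit the alkene only with its aryl group turned away from that methyl group, which sets the absolute configuration at both ring carbons.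

Step 8
Reactants: 13 (2R,3R)-3-[3-(tert-butyldiphenylsilyloxy)butyl]-2-(7-methoxy-2-oxo-2H-chromen-8-yl)-3-methylcyclobutan-1-one
Product: 15 (3R,4R)-3-[3-(tert-butyldiphenylsilyloxy)butyl]-4-(7-methoxy-2-oxo-2H-chromen-8-yl)-3-methylcyclobut-1-en-1-yl trifluoromethanesulfonate, via potassium enolate 14 (not isolated)
Conditions: KN(SiMe3)2, THF, −78 °C (13 added to the base); then PhNTf2, −78 to 0 °C
Reagents that add atoms: N-phenylbis(trifluoromethanesulfonimide), O=S(=O)(N(c1ccccc1)S(=O)(=O)C(F)(F)F)C(F)(F)F
Why: Kinetic enolate formation and O-triflation, in which the bulky amide base should take a proton from the open CH2 group and not the benzylic C–H, which is shielded by the neighbouring quaternary carbon and by a 2,6-dioxygenated aryl ring that cannot turn into conjugation with a strained cyclobutene enolate, so both stereocentres stay untouched.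

Step 9
Reactants: 15 (3R,4R)-3-[3-(tert-butyldiphenylsilyloxy)butyl]-4-(7-methoxy-2-oxo-2H-chromen-8-yl)-3-methylcyclobut-1-en-1-yl trifluoromethanesulfonate
Product: 16 8-[(1R,4R)-4-[3-(tert-butyldiphenylsilyloxy)butyl]-4-methylcyclobut-2-en-1-yl]-7-methoxy-2H-chromen-2-one
Conditions: Pd(OAc)2 (cat.), PPh3, HCO2H, Bu3N, DMF, 60 °C
Reagents that add atoms: none
Why: Palladium-catalysed formate reduction of an enol triflate (oxidative addition, exchange of triflate for formate, loss of CO2 to a palladium hydride, reductive elimination) replaces the triflate by hydrogen without touching the ring alkene, the silyl ether or the coumarin.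

Step 10
Reactants: 16 8-[(1R,4R)-4-[3-(tert-butyldiphenylsilyloxy)butyl]-4-methylcyclobut-2-en-1-yl]-7-methoxy-2H-chromen-2-one
Product: 17 8-[(1R,4R)-4-(3-hydroxybutyl)-4-methylcyclobut-2-en-1-yl]-7-methoxy-2H-chromen-2-one
Conditions: Bu4NF, AcOH, THF, rt
Reagents that add atoms: none
Why: Fluoride-induced cleavage of the silyl ether, buffered with acetic acid so that the coumarin lactone is not opened.

Step 11
Reactants: 17 8-[(1R,4R)-4-(3-hydroxybutyl)-4-methylcyclobut-2-en-1-yl]-7-methoxy-2H-chromen-2-one
Product: 18 7-methoxy-8-[(1R,4R)-4-methyl-4-(3-oxobutyl)cyclobut-2-en-1-yl]-2H-chromen-2-one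
Conditions: Dess–Martin periodinane, CH2Cl2, rt
Reagents that add atoms: none
Why: Dess–Martin oxidation of the secondary alcohol gives the methyl ketone under near-neutral conditions and removes the stereo-undefined carbinol centre.

Step 12
Reactants: 18 7-methoxy-8-[(1R,4R)-4-methyl-4-(3-oxobutyl)cyclobut-2-en-1-yl]-2H-chromen-2-one
Product: 19 7-methoxy-8-[(1R,4R)-4-methyl-4-(3-methylbut-3-en-1-yl)cyclobut-2-en-1-yl]-2H-chromen-2-one
Conditions: Zn, CH2Br2, TiCl4, THF/CH2Cl2, 0 °C to rt
Reagents that add atoms: dibromomethane, BrCBr
Why: Takai–Lombardo methylenation, whose non-basic zinc–titanium methylene reagent converts ketones into 1,1-disubstituted alkenes but leaves lactones alone, whereas the coumarin would be at risk from a basic phosphorus ylide or a titanocene methylidene.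

Step 13
Reactants: 19 7-methoxy-8-[(1R,4R)-4-methyl-4-(3-methylbut-3-en-1-yl)cyclobut-2-en-1-yl]-2H-chromen-2-one
Product: 20 8-[(1R,6R)-6-ethenyl-3,6-dimethylcyclohex-2-en-1-yl]-7-methoxy-2H-chromen-2-one
Conditions: second-generation Hoveyda–Grubbs catalyst RuCl2(H2IMes)(=CH-C6H4-2-OiPr) (cat.), ethylene (1 atm), toluene (0.005 M), 60 °C
Reagents that add atoms: none
Why: Ring-rearrangement metathesis, the known tandem of ring-opening and ring-closing metathesis on a cyclobutene that carries an alkene in a side chain: ruthenium methylidene adds across the strained Cb=C5 bond with the metal on C5, and cycloreversion leaves the methylene on Cb as the vinyl group (Ca) and a new alkylidene on C5. This alkylidene then takes the 1,1-disubstituted alkene of the side chain in a ring-closing metathesis that forms the C4=C5 double bond, closes the cyclohexene C1–C6 as a six-membered ring with a trisubstituted alkene, and gives methylidene back to the cycle. No stereocentre is formed or broken, so C1 and C6 keep the configuration set in step 7, and methyl cis to aryl on the four-membered ring becomes vinyl cis to aryl on the six-membered ring. Loss of cyclobutene strain drives the opening, and neither the trisubstituted ring alkene nor the vinyl group on quaternary C1 nor the electron-poor coumarin alkene should re-enter metathesis, so the product is an end point. The selectivity the step needs is metal on C5 and not on Cb (an alkylidene on Cb would close a cyclopentene), and the quaternary C1 beside Cb secures it by keeping the bulky metal fragment at the far carbon. Ethylene and high dilution hold the catalyst as methylidene and return any oligomer or wrongly opened alkylidene to the open triene, in which only the vinyl group on C6 is free enough to load ruthenium.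

Step 14
Reactants: 20 8-[(1R,6R)-6-ethenyl-3,6-dimethylcyclohex-2-en-1-yl]-7-methoxy-2H-chromen-2-one; 3 8-iodo-7-methoxy-2H-chromen-2-one
Product: 21 7-methoxy-8-[(1R,6R)-6-[(E)-2-(7-methoxy-2-oxo-2H-chromen-8-yl)ethenyl]-3,6-dimethylcyclohex-2-en-1-yl]-2H-chromen-2-one (CNP0156435.1)
Conditions: Pd(OAc)2 (cat.), Bu4NCl, NaHCO3, DMF, 90 °C
Reagents that add atoms: none
Why: Mizoroki–Heck reaction under Jeffery conditions, in which the arylpalladium iodide adds to the open CH2 end of the vinyl group and, since palladium then sits next to the quaternary C1, the only β-hydrogens are the benzylic ones, so syn elimination can give only the E-styryl alkene without double-bond migration.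

**Compound list**

1 | umbelliferone (7-hydroxy-2H-chromen-2-one) | O=c1ccc2ccc(O)cc2o1 | starting material
2 | 7-hydroxy-8-iodo-2H-chromen-2-one | O=c1ccc2ccc(O)c(I)c2o1 | intermediate
3 | 8-iodo-7-methoxy-2H-chromen-2-one | COc1ccc2ccc(=O)oc2c1I | intermediate
4 | hex-5-yn-2-one | C#CCCC(C)=O | starting material
5 | hex-5-yn-2-ol (racemic) | C#CCCC(C)O | intermediate
6 | tert-butyl(hex-5-yn-2-yloxy)diphenylsilane (racemic) | C#CCCC(C)O[Si](c1ccccc1)(c1ccccc1)C(C)(C)C | intermediate
7 | [(1E)-5-(tert-butyldiphenylsilyloxy)-2-methylhex-1-en-1-yl]dimethylalane | C[Al](C)/C=C(\C)CCC(C)O[Si](c1ccccc1)(c1ccccc1)C(C)(C)C | intermediate (not isolated)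
8 | 8-[(1E)-5-(tert-butyldiphenylsilyloxy)-2-methylhex-1-en-1-yl]-7-methoxy-2H-chromen-2-one | CC(O[Si](c1ccccc1)(c1ccccc1)C(C)(C)C)CC/C(C)=C/c1c(OC)ccc2ccc(=O)oc12 | intermediate
9 | (2R,5R)-2,5-dimethylpyrrolidine | C[C@@H]1CC[C@@H](C)N1 | starting material
10 | 1-[(2R,5R)-2,5-dimethylpyrrolidin-1-yl]ethan-1-one | CC(=O)N1[C@H](C)CC[C@H]1C | intermediate
11 | (2R,5R)-1-ethenylidene-2,5-dimethylpyrrolidin-1-ium trifluoromethanesulfonate | C=C=[N+]1[C@H](C)CC[C@H]1C.[O-]S(=O)(=O)C(F)(F)F | intermediate (not isolated)
12 | (2R,5R)-1-[(2R,3R)-3-[3-(tert-butyldiphenylsilyloxy)butyl]-2-(7-methoxy-2-oxo-2H-chromen-8-yl)-3-methylcyclobutylidene]-2,5-dimethylpyrrolidin-1-ium trifluoromethanesulfonate | CC(O[Si](c1ccccc1)(c1ccccc1)C(C)(C)C)CC[C@]1(C)CC(=[N+]2[C@H](C)CC[C@H]2C)[C@H]1c1c(OC)ccc2ccc(=O)oc12.[O-]S(=O)(=O)C(F)(F)F | intermediate (not isolated)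
13 | (2R,3R)-3-[3-(tert-butyldiphenylsilyloxy)butyl]-2-(7-methoxy-2-oxo-2H-chromen-8-yl)-3-methylcyclobutan-1-one (methyl cis to aryl; both epimers at the silyloxy carbon) | CC(O[Si](c1ccccc1)(c1ccccc1)C(C)(C)C)CC[C@]1(C)CC(=O)[C@H]1c1c(OC)ccc2ccc(=O)oc12 | intermediate
14 | potassium (3R,4R)-3-[3-(tert-butyldiphenylsilyloxy)butyl]-4-(7-methoxy-2-oxo-2H-chromen-8-yl)-3-methylcyclobut-1-en-1-olate | CC(O[Si](c1ccccc1)(c1ccccc1)C(C)(C)C)CC[C@]1(C)C=C([O-])[C@H]1c1c(OC)ccc2ccc(=O)oc12.[K+] | intermediate (not isolated)
15 | (3R,4R)-3-[3-(tert-butyldiphenylsilyloxy)butyl]-4-(7-methoxy-2-oxo-2H-chromen-8-yl)-3-methylcyclobut-1-en-1-yl trifluoromethanesulfonate | CC(O[Si](c1ccccc1)(c1ccccc1)C(C)(C)C)CC[C@]1(C)C=C(OS(=O)(=O)C(F)(F)F)[C@H]1c1c(OC)ccc2ccc(=O)oc12 | intermediate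
16 | 8-[(1R,4R)-4-[3-(tert-butyldiphenylsilyloxy)butyl]-4-methylcyclobut-2-en-1-yl]-7-methoxy-2H-chromen-2-one | CC(O[Si](c1ccccc1)(c1ccccc1)C(C)(C)C)CC[C@]1(C)C=C[C@H]1c1c(OC)ccc2ccc(=O)oc12 | intermediate
17 | 8-[(1R,4R)-4-(3-hydroxybutyl)-4-methylcyclobut-2-en-1-yl]-7-methoxy-2H-chromen-2-one (both carbinol epimers) | CC(O)CC[C@]1(C)C=C[C@H]1c1c(OC)ccc2ccc(=O)oc12 | intermediate
18 | 7-methoxy-8-[(1R,4R)-4-methyl-4-(3-oxobutyl)cyclobut-2-en-1-yl]-2H-chromen-2-one | CC(=O)CC[C@]1(C)C=C[C@H]1c1c(OC)ccc2ccc(=O)oc12 | intermediate
19 | 7-methoxy-8-[(1R,4R)-4-methyl-4-(3-methylbut-3-en-1-yl)cyclobut-2-en-1-yl]-2H-chromen-2-one (methyl cis to aryl) | C=C(C)CC[C@]1(C)C=C[C@H]1c1c(OC)ccc2ccc(=O)oc12 | intermediate (key-step precursor)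
20 | 8-[(1R,6R)-6-ethenyl-3,6-dimethylcyclohex-2-en-1-yl]-7-methoxy-2H-chromen-2-one (vinyl cis to aryl) | C=C[C@@]1(C)CCC(C)=C[C@H]1c1c(OC)ccc2ccc(=O)oc12 | intermediate (key-step product)
21 | 7-methoxy-8-[(1R,6R)-6-[(E)-2-(7-methoxy-2-oxo-2H-chromen-8-yl)ethenyl]-3,6-dimethylcyclohex-2-en-1-yl]-2H-chromen-2-one | COc1ccc2ccc(=O)oc2c1/C=C/[C@@]1(C)CCC(C)=C[C@H]1c1c(OC)ccc2ccc(=O)oc12 | target

**Step count**

Total: 14 steps. Longest linear sequence: 11 steps (from 4 through steps 3, 4, 5, 7, 8, 9, 10, 11, 12, 13 and 14 to 21).

**Steps most likely to fail**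

Step 7 (keteniminium cycloaddition). The hindered trisubstituted alkene may add more slowly than the unsubstituted keteniminium ion decomposes. The two alkene faces may not be told apart well enough by the auxiliary. The benzylic centre next to the iminium carbon may epimerise through the enamine before hydrolysis. The fallback sets out from 8 and comes back at 13. Cycloaddition of 8 with dichloroketene (Cl3CCOCl, Zn, Et2O, ultrasound), an achiral and far more reactive ketene that adds suprafacially with its carbonyl carbon on the aryl-bearing alkene carbon, should give the racemic 2,2-dichlorocyclobutanone F1. Reductive dechlorination (Zn, AcOH, rt) should give the racemic cyclobutanone F2. Preparative chromatography on a chiral stationary phase then delivers 13, and the route continues with step 8.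

Step 13 (key step). The ruthenium alkylidene may form on Cb instead of C5 and close a cyclopentene. The C5 alkylidene may be held as a chelate by the neighbouring methoxy oxygen. It may also fail to engage the hindered 1,1-disubstituted alkene, so that oligomers build up. The fallback sets out from 18 and comes back at 20, so step 12 is then not needed. Ring-opening cross-metathesis of 18 with ethylene (first-generation Grubbs catalyst RuCl2(PCy3)2(=CHPh), ethylene 1 atm, CH2Cl2, rt) should give 8-[(3R,4R)-4-ethenyl-4-methyl-7-oxooct-1-en-3-yl]-7-methoxy-2H-chromen-2-one F3, in which the regiochemistry of opening no longer matters. Treatment with one equivalent of the molybdenum alkylidene Mo(N-2,6-iPr2C6H3)(CHCMe2Ph)[OCMe(CF3)2]2 (benzene, rt) should then load the metal on the only accessible vinyl group, the one on C6. The resulting alkylidene olefinates the methyl ketone intramolecularly (alkylidene-mediated olefin metathesis followed by carbonyl olefination). This forms C4=C5 and the six-membered ring of 20 from a carbonyl group instead of from a hindered alkene.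

Step 14 (Heck coupling). Insertion of the vinyl group, which is neopentyl-like and has the aryl-bearing C6 as neighbour, into the hindered arylpalladium species may be slower than reductive loss of iodine from 3 or decay of the catalyst. The fallback sets out from 19, with 3 as the aryl source, and comes back at 21. Suzuki–Miyaura vinylation of 3 (potassium vinyltrifluoroborate, PdCl2(dppf), Et3N, n-PrOH, reflux) should give 8-ethenyl-7-methoxy-2H-chromen-2-one F4. Treating 19 with an excess of F4 and the second-generation Hoveyda–Grubbs catalyst RuCl2(H2IMes)(=CH-C6H4-2-OiPr) (toluene, 60 °C, argon) runs the rearrangement as a ring-opening cross-metathesis followed by ring-closing metathesis. The arylmethylidene formed from F4 opens the cyclobutene and places the aryl-bearing carbon on Cb, with E geometry expected next to the quaternary centre. Ring closure releases methylidene, which F4 converts back into the arylmethylidene with loss of ethylene. The styryl unit of 21 is thus installed without a separate coupling step.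

**Further compounds**

F1 | step 7 | racemic 3-[3-(tert-butyldiphenylsilyloxy)butyl]-2,2-dichloro-4-(7-methoxy-2-oxo-2H-chromen-8-yl)-3-methylcyclobutan-1-one (methyl cis to aryl; both enantiomers shown) | CC(O[Si](c1ccccc1)(c1ccccc1)C(C)(C)C)CC[C@]1(C)C(Cl)(Cl)C(=O)[C@H]1c1c(OC)ccc2ccc(=O)oc12.CC(O[Si](c1ccccc1)(c1ccccc1)C(C)(C)C)CC[C@@]1(C)C(Cl)(Cl)C(=O)[C@@H]1c1c(OC)ccc2ccc(=O)oc12
F2 | step 7 | racemic 3-[3-(tert-butyldiphenylsilyloxy)butyl]-2-(7-methoxy-2-oxo-2H-chromen-8-yl)-3-methylcyclobutan-1-one (methyl cis to aryl; 13 together with its enantiomer) | CC(O[Si](c1ccccc1)(c1ccccc1)C(C)(C)C)CC[C@]1(C)CC(=O)[C@H]1c1c(OC)ccc2ccc(=O)oc12.CC(O[Si](c1ccccc1)(c1ccccc1)C(C)(C)C)CC[C@@]1(C)CC(=O)[C@@H]1c1c(OC)ccc2ccc(=O)oc12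
F3 | step 13 | 8-[(3R,4R)-4-ethenyl-4-methyl-7-oxooct-1-en-3-yl]-7-methoxy-2H-chromen-2-one | CC(=O)CC[C@](C)(C=C)[C@@H](C=C)c1c(OC)ccc2ccc(=O)oc12
F4 | step 14 | 8-ethenyl-7-methoxy-2H-chromen-2-one | C=Cc1c(OC)ccc2ccc(=O)oc12
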